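Atom numbering of the target is used for every intermediate: C1 = C(OH)(C7H2OBz), C2 = CH(OBz), C3=C4, C5 = CH(OBz), C6 = CH(OH). In the bicyclic intermediates C2 and C5 are the bridgeheads; "exo" means the face of the oxygen bridge.

## The problem

The target 18 is a single cyclohex-3-ene ring in which C1, C2, C5, C6 and the exocyclic C7 all carry oxygen; nothing has to be fused, but five oxygens must be sorted into three benzoates (C2, C5, C7) and two free hydroxyls (tertiary C1, secondary C6). The four stereocentres are (1S,2S,5S,6S): C1–OH, C6–OH and the C5 oxygen lie on one face, and the C2 oxygen lies on the other, cis to C7. C1 is quaternary and cannot be corrected once set, so it is the natural control element. Held in a rigid frame it can fix C6 (cis-diol) and, through the C7 arm, deliver oxygen to C2 from the opposite face. The two allylic benzoates can ionise or eliminate towards an aromatic ring under strong acid or base. The cis-vicinal C5–OBz/C6–OH pair invites acyl migration under base, so the last steps must be mild and not basic. The enabling feature is that the C2 and C5 oxygens sit 1,4 across C3=C4 in the ring. Joining them through one oxygen gives a 7-oxabicyclo[2.2.1]hept-5-ene, the furan Diels–Alder skeleton: furan supplies C2–C3=C4–C5 and the oxygen, and a 2-substituted acrolein supplies C1, C6 and C7. In that bicycle the bridge defines the exo face, which accounts for the all-cis C1–OH/C6–OH/C5–O relationship, and only C2 has to be inverted when the bridge is opened.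

## Retrosynthesis

**18 from 17.** No skeletal bond is cut. The C1/C6 diol is masked as an acetonide in 17, which is the exact complement of the three benzoates, and is released last with aqueous acid so that no base touches the cis C5–OBz/C6–OH pair.

**17 from 13.** The C2–O bond of the C2 benzoate is cut and C2 is reconnected to the C5 oxygen, which gives the oxygen-bridged benzoate 13. An external nucleophile would have to choose between C2 and C5, and between direct and allylic attack. The endo C7 benzoate of 13 can reach only C2, and only from the face opposite the bridge. Forward, a Lewis acid must open the bridge through the dioxanylium ion 14; hydrolysis gives the hydroxy benzoates 15 and 16, and both converge on 17 after benzoylation. The precursor 13 is simpler because every stereochemical relationship is reduced to exo versus endo on a rigid bicycle.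

**13 from 8.** The acetonide and the C7 ester are removed (13 to 12 to triol 10), and then the two C–O bonds at C1 and C6 are cut to give the diene alcohol 8. A cis-dihydroxylation from the exo face sets C1 and C6 together and turns C7 endo. The forward reaction must pick the C1=C6 alkene over C3=C4; the free allylic hydroxyl of 8 is used to direct OsO4 through its osmate ester 9.

**8 from 5.** The C1=C6 alkene is traced back to the bromo aldehyde 5. Direct loss of HBr from 5 is not relied on: the bicycle offers no antiperiplanar hydrogen, and 5 reverts to its components on warming. Instead 5 is reduced to the bromohydrin 6, which is closed to the spiro-epoxide 7, and 7 is isomerised to 8 by a syn elimination. The only β-hydrogens not on a bridgehead are on C6, so the regiochemistry is unambiguous.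

**5 from 3 and 4.** The C1–C2 and C5–C6 bonds are cut, which is the Diels–Alder disconnection to furan 4 and 2-bromoacrolein 3. This one step makes the carbocycle, places both allylic oxygens and fixes the absolute configuration at the bridgeheads. It demands a catalyst that selects one face of the dienophile at low temperature. 3 comes from acrolein 1 through the dibromide 2.

## Roads not taken

**Alternative 1:** The cut is C1–C2, made together with the C3=C4 alkene by an Ireland–Claisen ring contraction of a silyl ketene acetal derived from a carbohydrate lactone, giving acid A1.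
- Merits: the absolute configuration comes from the chiral pool. One step builds the ring, the quaternary C1, the C2 stereocentre and the alkene in the right place. No reversible or strained intermediate is involved.
- Weak points: the rearrangement substrate is long to prepare, and the lactone enolate carries a β-alkoxy group that can be lost by elimination. A1 still needs reduction of the acid to C7. Its acetonide spans C5/C6, whereas the target needs C5 acylated and C6 free, so the cis C5/C6 diol would have to be differentiated late. The tertiary MOM ether and the PMB ether need two further removals.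
- Comparison: this road is better in guaranteed enantiopurity and in avoiding a labile cycloadduct. The chosen plan sets against it a much shorter sequence from bulk chemicals and a C1/C6 acetonide that leaves exactly the three hydroxyls to be benzoylated.

**Alternative 2:** The cut is C2–C3, closed by an intramolecular Nozaki–Hiyama–Kishi addition of a (Z)-vinyl iodide to the C2 aldehyde of a pentose-derived chain, giving cyclohexenol A2.
- Merits: A2 is one benzoylation and one acetonide removal from the target; its benzoate is compound 17 of the present route. C1, C5 and C6 come from the sugar, and the organochromium step tolerates esters.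
- Weak points: the C2 carbinol configuration is set by diastereoselection in the ring closure with no obvious control element. The branched open-chain precursor, with its quaternary centre, (Z)-vinyl iodide and aldehyde, takes many steps. Divalent chromium is used in excess.
- Comparison: the end game is as good as or better than the one chosen here, since it needs no Lewis-acid ring opening. The chosen plan sets against it a stereospecific inversion at C2 and far fewer steps to the cyclohexene.

**Alternative 3:** The cut is the C6–O bond, formed by a chiral Brønsted acid-catalysed hemiacetalisation and oxa-Michael addition that desymmetrises an achiral cyclohexadienone, giving dioxolane enone A3.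
- Merits: very short and catalytic; the tether forces C1–O and C6–O cis; the substrate comes from a cheap phenol.
- Weak points: A3 has the wrong oxidation pattern, with the ketone at C4, the alkene at C2=C3 and a methylene at C5. Reaching the target needs oxygenation at C5, carbonyl reduction and a 1,3-allylic transposition that puts oxygen on C2. This creates two new stereocentres (C5, C2) without a clear source of control, and the acetal must be removed at the end.
- Comparison: the front end is superior in brevity and catalyst economy. The chosen plan sets against it that all oxygens sit on the correct carbons after the dihydroxylation and that C2 and C5 take their configuration from the bicycle.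

Key step: step 2

Assumption: the tryptophan-derived boron catalyst is taken to show the same sense of induction with furan as with cyclopentadiene, so the catalyst from (S)-tryptophan is specified; if the opposite bridgehead configuration were found, its mirror image from (R)-tryptophan would be used.

Remark: aldehyde 5 reverts to 3 and 4 on warming and is carried into step 3 cold and without storage.

## Route

Step 1
Reactants: 1 acrolein
Product: 3 2-bromoacrolein (2-bromoprop-2-enal), via 2,3-dibromopropanal 2 (not isolated)
Conditions: Br2, CH2Cl2, −78 °C; then Et3N, −78 → 0 °C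
Reagents that add atoms: bromine, BrBr
Why: Bromine adds across the enal and the amine removes the acidic α-hydrogen with loss of the β-bromide (bromination–dehydrobromination), a standard preparation of this dienophile.

Step 2
Reactants: 3 2-bromoacrolein; 4 furan
Product: 5 (1R,2R,4R)-2-bromo-7-oxabicyclo[2.2.1]hept-5-ene-2-carbaldehyde (formyl exo, bromine endo)
Conditions: (4S)-2-butyl-4-(1H-indol-3-ylmethyl)-3-tosyl-1,3,2-oxazaborolidin-5-one (10 mol %), furan (excess), CH2Cl2, −78 °C; cold work-up
Reagents that add atoms: none
Why: The aldehyde binds to boron in its s-cis form and the indole ring covers one face of the dienophile, so furan adds to the open face in a concerted, asynchronous Lewis-acid-catalysed [4+2] cycloaddition that forms C1–C2 and C5–C6. The closest known reaction type is the enantioselective Diels–Alder reaction of 2-bromoacrolein with cyclopentadiene and with furan under this class of oxazaborolidinone. The six-membered carbocycle C1–C6 is closed by intermolecular suprafacial cycloaddition, and the oxygen bridge between C2 and C5 is carried in by furan. The configuration at C1 is set by the enantioface of the dienophile chosen by the catalyst, and the bridgeheads C2 and C5 follow from the exo-formyl transition state on that face. The step needs enantioface selectivity, secured by the catalyst, and exo selectivity, secured by the α-bromo substituent. An endo adduct formed on the same dienophile face would carry mirror-image bridgeheads and would erode the enantiomeric purity once C1 becomes trigonal in step 4. Low temperature is required because the adduct is formed reversibly.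

Step 3
Reactants: 5 (1R,2R,4R)-2-bromo-7-oxabicyclo[2.2.1]hept-5-ene-2-carbaldehyde
Product: 7 (1R,2R,4R)-spiro[7-oxabicyclo[2.2.1]hept-5-ene-2,2'-oxirane] (epoxide oxygen exo), via bromohydrin 6 (not isolated)
Conditions: NaBH4, THF/H2O, −20 → 0 °C; then aq NaOH, 0 °C → rt
Reagents that add atoms: none
Why: Borohydride reduction removes the aldehyde that drives cycloreversion, and the alkoxide then displaces the endo tertiary bromide with inversion (intramolecular Williamson closure, 3-exo-tet), a standard fate of α-bromo aldehyde cycloadducts; the bridgeheads are untouched.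

Step 4
Reactants: 7 (1R,2R,4R)-spiro[7-oxabicyclo[2.2.1]hept-5-ene-2,2'-oxirane]
Product: 8 [(1R,4S)-7-oxabicyclo[2.2.1]hepta-2,5-dien-2-yl]methanol
Conditions: diethylaluminium 2,2,6,6-tetramethylpiperidide (from TMPH, n-BuLi, Et2AlCl), toluene, 0 °C; aq potassium sodium tartrate
Reagents that add atoms: none
Why: Aluminium amide isomerisation of an epoxide to an allylic alcohol proceeds by a cyclic syn elimination, and the exo C6–H lies syn to the exo epoxide oxygen; the only other β-hydrogen is on the C2 bridgehead and cannot be removed, so a single alkene isomer is expected. C1 becomes trigonal by design and the bridgeheads keep the chirality.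

Step 5
Reactants: 8 [(1R,4S)-7-oxabicyclo[2.2.1]hepta-2,5-dien-2-yl]methanol
Product: 10 (1R,2S,3S,4S)-2-(hydroxymethyl)-7-oxabicyclo[2.2.1]hept-5-ene-2,3-diol (both ring hydroxyls exo), via osmate ester 9 (not isolated)
Conditions: OsO4 (1.0 equiv), TMEDA, CH2Cl2, −78 °C; then aq Na2SO3, THF, 50 °C
Reagents that add atoms: osmium tetroxide, O=[Os](=O)(=O)=O
Why: In hydrogen-bond-directed dihydroxylation the OsO4·TMEDA complex is held by the allylic hydroxyl, so the trisubstituted C1=C6 alkene should react in preference to C3=C4. Attack from the exo face, the usual face of oxanorbornenes, sets C1–OH and C6–OH cis to the bridge and turns C7 endo.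

Step 6
Reactants: 10 (1R,2S,3S,4S)-2-(hydroxymethyl)-7-oxabicyclo[2.2.1]hept-5-ene-2,3-diol; 11 benzoyl chloride
Product: 12 [(1R,2S,3S,4S)-2,3-dihydroxy-7-oxabicyclo[2.2.1]hept-5-en-2-yl]methyl benzoate
Conditions: BzCl (1.05 equiv), pyridine, CH2Cl2, −30 → 0 °C
Reagents that add atoms: benzoyl chloride, O=C(Cl)c1ccccc1
Why: Selective acylation of the primary hydroxyl over the hindered secondary and the tertiary hydroxyl installs the C7 benzoate that is kept in the target and serves as the neighbouring group in step 8.

Step 7
Reactants: 12 [(1R,2S,3S,4S)-2,3-dihydroxy-7-oxabicyclo[2.2.1]hept-5-en-2-yl]methyl benzoate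
Product: 13 [(1R,2R,3S,4S)-2,3-(isopropylidenedioxy)-7-oxabicyclo[2.2.1]hept-5-en-2-yl]methyl benzoate (exo acetonide)
Conditions: Me2C(OMe)2, PPTS (cat.), acetone, rt
Reagents that add atoms: 2,2-dimethoxypropane, COC(C)(C)OC
Why: Acetal exchange on the cis exo diol gives the cis-fused dioxolane and masks exactly the two hydroxyls that are free in the target.

Step 8
Reactants: 13 [(1R,2R,3S,4S)-2,3-(isopropylidenedioxy)-7-oxabicyclo[2.2.1]hept-5-en-2-yl]methyl benzoate; 11 benzoyl chloride
Product: 17 [(3aR,4S,7S,7aS)-4,7-bis(benzoyloxy)-2,2-dimethyl-7,7a-dihydro-1,3-benzodioxol-3a(4H)-yl]methyl benzoate, via dioxanylium zwitterion 14 (not isolated), via C7-benzoate diol 15 (not isolated), via C2-benzoate diol 16 (not isolated)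
Conditions: BF3·OEt2 (1.2 equiv), CH2Cl2, −40 → 0 °C; aq NaHCO3; crude diols, then BzCl, pyridine, DMAP, CH2Cl2, 0 °C → rt
Reagents that add atoms: water, O; benzoyl chloride, O=C(Cl)c1ccccc1
Why: The Lewis acid activates the strained allylic bridge and the carbonyl oxygen of the endo C7 benzoate, anti to the C2–O bond, displaces it with inversion (neighbouring-group participation through a six-membered acyloxonium ion, as in acid-mediated openings of oxanorbornanes with ester participation), while C5 keeps the bridge oxygen. Hydrolysis of 14 gives the two hydroxy benzoates 15 and 16, and both give the same tribenzoate 17 on acylation of the free secondary and primary hydroxyls.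

Step 9
Reactants: 17 [(3aR,4S,7S,7aS)-4,7-bis(benzoyloxy)-2,2-dimethyl-7,7a-dihydro-1,3-benzodioxol-3a(4H)-yl]methyl benzoate
Product: 18 [(1S,2S,5S,6S)-2,5-bis(benzoyloxy)-1,6-dihydroxycyclohex-3-en-1-yl]methyl benzoate (CNP0128482.4)
Conditions: TFA/H2O (9:1), CH2Cl2, 0 °C → rt
Reagents that add atoms: none
Why: Acid-catalysed acetal hydrolysis frees the C1 and C6 hydroxyls without base, so the cis C5 benzoate should not migrate and the allylic esters should stay in place.

## Compound list

1 | acrolein (prop-2-enal) | C=CC=O | starting material
2 | 2,3-dibromopropanal | O=CC(Br)CBr | intermediate (not isolated)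
3 | 2-bromoacrolein (2-bromoprop-2-enal) | C=C(Br)C=O | intermediate
4 | furan | c1ccoc1 | starting material
5 | (1R,2R,4R)-2-bromo-7-oxabicyclo[2.2.1]hept-5-ene-2-carbaldehyde (formyl exo, bromine endo) | O=C[C@]1(Br)[C@H]2C=C[C@H](O2)C1 | intermediate
6 | [(1R,2S,4R)-2-bromo-7-oxabicyclo[2.2.1]hept-5-en-2-yl]methanol (bromine endo) | OC[C@]1(Br)[C@H]2C=C[C@H](O2)C1 | intermediate (not isolated)
7 | (1R,2R,4R)-spiro[7-oxabicyclo[2.2.1]hept-5-ene-2,2'-oxirane] (epoxide oxygen exo, CH2 endo) | C1O[C@@]12[C@H]3C=C[C@H](O3)C2 | intermediate
8 | [(1R,4S)-7-oxabicyclo[2.2.1]hepta-2,5-dien-2-yl]methanol | OCC1=C[C@@H]2C=C[C@H]1O2 | intermediate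
9 | TMEDA-chelated dioxo osmate ester of hexavalent osmium spanning the exo oxygens on C1 and C6 of 8 | OC[C@]12O[Os-2]3(=O)(=O)(O[C@H]1[C@@H]4C=C[C@H]2O4)[N+](C)(C)CC[N+]3(C)C | intermediate (not isolated)
10 | (1R,2S,3S,4S)-2-(hydroxymethyl)-7-oxabicyclo[2.2.1]hept-5-ene-2,3-diol (2-exo,3-exo-diol) | OC[C@@]1(O)[C@H]2C=C[C@H](O2)[C@@H]1O | intermediate
11 | benzoyl chloride | O=C(Cl)c1ccccc1 | starting material
12 | [(1R,2S,3S,4S)-2,3-dihydroxy-7-oxabicyclo[2.2.1]hept-5-en-2-yl]methyl benzoate | O=C(OC[C@@]1(O)[C@H]2C=C[C@H](O2)[C@@H]1O)c1ccccc1 | intermediate
13 | [(1R,2R,3S,4S)-2,3-(isopropylidenedioxy)-7-oxabicyclo[2.2.1]hept-5-en-2-yl]methyl benzoate (exo acetonide, benzoyloxymethyl endo) | O=C(OC[C@]12OC(C)(C)O[C@H]1[C@@H]3C=C[C@H]2O3)c1ccccc1 | intermediate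
14 | zwitterion: 2-phenyl-1,3-dioxan-2-ylium ring joining the C7 and C2 oxygens on the face opposite the former bridge, C5–O–BF3 anion, C1/C6 acetonide | F[B-](F)(F)O[C@H]1C=C[C@@H]2[O+]=C(c3ccccc3)OC[C@@]24OC(C)(C)O[C@@H]14 | intermediate (not isolated)
15 | [(3aR,4S,7S,7aS)-4,7-dihydroxy-2,2-dimethyl-7,7a-dihydro-1,3-benzodioxol-3a(4H)-yl]methyl benzoate (C7 benzoate; C2–OH and C5–OH free) | O=C(OC[C@]12OC(C)(C)O[C@H]1[C@@H](O)C=C[C@@H]2O)c1ccccc1 | intermediate (not isolated)
16 | (3aR,4S,7S,7aS)-7-hydroxy-3a-(hydroxymethyl)-2,2-dimethyl-3a,4,7,7a-tetrahydro-1,3-benzodioxol-4-yl benzoate (C2 benzoate; C7–OH and C5–OH free) | OC[C@]12OC(C)(C)O[C@H]1[C@@H](O)C=C[C@@H]2OC(=O)c1ccccc1 | intermediate (not isolated)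
17 | [(3aR,4S,7S,7aS)-4,7-bis(benzoyloxy)-2,2-dimethyl-7,7a-dihydro-1,3-benzodioxol-3a(4H)-yl]methyl benzoate | O=C(OC[C@]12OC(C)(C)O[C@H]1[C@@H](OC(=O)c3ccccc3)C=C[C@@H]2OC(=O)c4ccccc4)c5ccccc5 | intermediate
18 | [(1S,2S,5S,6S)-2,5-bis(benzoyloxy)-1,6-dihydroxycyclohex-3-en-1-yl]methyl benzoate | O=C(OC[C@@]1(O)[C@@H](OC(=O)c2ccccc2)C=C[C@H](OC(=O)c2ccccc2)[C@@H]1O)c1ccccc1 | target

## Step count and least certain steps

Total: 9 steps. Longest linear sequence: 9 steps from acrolein 1; furan 4 and benzoyl chloride 11 enter as commercial partners.

**Step 2 (key step).** What may go wrong: cycloreversion of the adduct during work-up, and lower facial or exo selectivity with the less reactive, aromatic diene, either of which lowers the enantiomeric purity carried into 8. Fallback, from 3 and 4 back to 7: the cycloaddition is run with the achiral Lewis acid BF3·OEt2 at −78 °C to give the racemic exo-formyl adduct F1, which is reduced in the same flask with NaBH4 to the racemic bromohydrin F2. Esterification with (S)-2-methoxy-2-phenylacetic acid (DCC, DMAP) gives the wanted (1R,2S,4R) ester F3 and its (1S,2R,4S) diastereomer F4, which are separated by crystallisation or chromatography. Aqueous NaOH in THF on F3 cleaves the ester and closes the epoxide in one operation to give 7.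

**Step 8.** What may go wrong: ionisation of the C5–O bond instead of the C2–O bond, capture of the allyl cation at C4, loss of the acetonide under the Lewis acid, or elimination towards an arene. Fallback, from 13 back to 17, with a stronger and irreversible neighbouring group: K2CO3/MeOH removes the benzoate to give the acetonide alcohol F5, and Boc2O with DMAP gives the tert-butyl carbonate F6. BF3·OEt2 then brings about the same anti displacement at C2 by the carbonate carbonyl, made irreversible by loss of 2-methylpropene, to give the six-membered cyclic carbonate F7 with C5–OH free. K2CO3/MeOH opens the carbonate to the acetonide triol F8, and BzCl, pyridine and DMAP convert F8 into 17.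

**Step 4.** What may go wrong: slow syn elimination because a strained diene is formed, competing metalation or nucleophilic opening at the epoxide CH2, Lewis-acid-induced skeletal rearrangement, and acid-triggered aromatisation of the product. Fallback, from 5 back to 8, moving the elimination to the ester oxidation level: NaClO2/NaH2PO4/2-methylbut-2-ene oxidises 5 to the bromo acid F9 and Me3SiCHN2 gives the methyl ester F10. KOt-Bu in THF at low temperature eliminates HBr to give the diene ester F11, the way 2-halonorbornene carboxylic acid derivatives are dehydrohalogenated to norbornadienes. i-Bu2AlH at −78 °C reduces F11 to 8.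

**Step 5.** What may go wrong: insufficient site selectivity, with osmylation of C3=C4 or of both alkenes. Fallback, from 8 back to 12, avoiding osmium and using only hydroxyl-directed epoxidations: VO(acac)2/t-BuOOH epoxidises only the allylic-alcohol alkene from the exo face to give the epoxy alcohol F12, and I2/PPh3/imidazole gives the epoxy iodide F13. Zn in ethanol opens F13 reductively to the transposed allylic alcohol F14, with an exocyclic C1=C7 methylene and C6–OH exo. A second VO(acac)2/t-BuOOH epoxidation, delivered syn to the C6 hydroxyl, gives the spiro-epoxy alcohol F15 with the epoxide oxygen exo and C7 endo. PhCO2H with Ti(OiPr)4 opens F15 at the primary C7 to give 12.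

## Further compounds

F1 | step 2 | racemic 2-bromo-7-oxabicyclo[2.2.1]hept-5-ene-2-carbaldehyde (formyl exo; both enantiomers) | O=C[C@]1(Br)[C@H]2C=C[C@H](O2)C1.O=C[C@@]1(Br)[C@@H]2C=C[C@@H](O2)C1
F2 | step 2 | racemic (2-bromo-7-oxabicyclo[2.2.1]hept-5-en-2-yl)methanol (bromine endo; both enantiomers) | OC[C@]1(Br)[C@H]2C=C[C@H](O2)C1.OC[C@@]1(Br)[C@@H]2C=C[C@@H](O2)C1
F3 | step 2 | [(1R,2S,4R)-2-bromo-7-oxabicyclo[2.2.1]hept-5-en-2-yl]methyl (S)-2-methoxy-2-phenylacetate | CO[C@H](C(=O)OC[C@]1(Br)[C@H]2C=C[C@H](O2)C1)c1ccccc1
F4 | step 2 | [(1S,2R,4S)-2-bromo-7-oxabicyclo[2.2.1]hept-5-en-2-yl]methyl (S)-2-methoxy-2-phenylacetate | CO[C@H](C(=O)OC[C@@]1(Br)[C@@H]2C=C[C@@H](O2)C1)c1ccccc1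
F5 | step 8 | [2,3-exo-(isopropylidenedioxy)-7-oxabicyclo[2.2.1]hept-5-en-2-yl]methanol (configuration as in 13) | OC[C@]12OC(C)(C)O[C@H]1[C@@H]3C=C[C@H]2O3
F6 | step 8 | tert-butyl [2,3-exo-(isopropylidenedioxy)-7-oxabicyclo[2.2.1]hept-5-en-2-yl]methyl carbonate (configuration as in 13) | CC(C)(C)OC(=O)OC[C@]12OC(C)(C)O[C@H]1[C@@H]3C=C[C@H]2O3
F7 | step 8 | six-membered cyclic carbonate joining the C7 and C2 oxygens, C5–OH free, C1/C6 acetonide (configuration as in 15) | O[C@H]1C=C[C@@H]2OC(=O)OC[C@@]24OC(C)(C)O[C@@H]14
F8 | step 8 | (3aR,4S,7S,7aS)-3a-(hydroxymethyl)-2,2-dimethyl-3a,4,7,7a-tetrahydro-1,3-benzodioxole-4,7-diol | OC[C@]12OC(C)(C)O[C@H]1[C@@H](O)C=C[C@@H]2O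
F9 | step 4 | (1R,2R,4R)-2-bromo-7-oxabicyclo[2.2.1]hept-5-ene-2-carboxylic acid (bromine endo) | OC(=O)[C@]1(Br)[C@H]2C=C[C@H](O2)C1
F10 | step 4 | methyl (1R,2R,4R)-2-bromo-7-oxabicyclo[2.2.1]hept-5-ene-2-carboxylate | COC(=O)[C@]1(Br)[C@H]2C=C[C@H](O2)C1
F11 | step 4 | methyl (1R,4S)-7-oxabicyclo[2.2.1]hepta-2,5-diene-2-carboxylate | COC(=O)C1=C[C@@H]2C=C[C@H]1O2
F12 | step 5 | (2,3-exo-epoxy-7-oxabicyclo[2.2.1]hept-5-en-2-yl)methanol (epoxide on the bridge face, bridgeheads as in 8) | OC[C@]12O[C@H]1[C@@H]3C=C[C@H]2O3
F13 | step 5 | 2,3-exo-epoxy-2-(iodomethyl)-7-oxabicyclo[2.2.1]hept-5-ene (configuration as in F12) | IC[C@]12O[C@H]1[C@@H]3C=C[C@H]2O3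
F14 | step 5 | 3-methylene-7-oxabicyclo[2.2.1]hept-5-en-2-exo-ol (C6–OH exo, bridgeheads as in 8) | C=C1[C@@H](O)[C@@H]2C=C[C@H]1O2
F15 | step 5 | spiro[7-oxabicyclo[2.2.1]hept-5-ene-2,2'-oxiran]-3-exo-ol (epoxide oxygen exo, CH2 endo) | C1O[C@@]12[C@H]3C=C[C@H](O3)[C@@H]2O
A1 | alternative 1 | cyclohexene carboxylic acid with C1–OMOM, C2–OPMB and C5,C6-acetonide | OC(=O)[C@@]1(OCOC)[C@@H](OCc3ccc(OC)cc3)C=C[C@H](OC(C)(C)O2)[C@@H]12
A2 | alternative 2 | cyclohexenol with free C2–OH, C1,C6-acetonide and C5, C7 benzoates | O=C(OC[C@@]1(OC(C)(C)O2)[C@@H](O)C=C[C@H](OC(=O)c3ccccc3)[C@@H]12)c1ccccc1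
A3 | alternative 3 | cis-fused cyclohexyl dioxolane enone with C1 and C6 set and the C7 benzoate | O=C(OC[C@@]1(O[C@H](C2CCCCC2)O3)C=CC(=O)C[C@@H]13)c1ccccc1
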